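**Plan**

- Oxane numbering: O1, C2 (2-arylethyl chain to guaiacyl ring A), C3, C4 (OH), C5, C6 (ring B). Retrosynthetic cuts, in order: the three phenol protecting groups and the C4 carbinol (back to the oxan-4-one); the C5–C6 bond, which opens the ring to an acyclic ring B benzyl ether carrying a 2-acetoxyallyl group; the O1–CH2(ring B) ether bond; the C2–C3 bond (aldehyde plus C3 unit).
- Enabling feature: C6 is both benzylic to the trioxygenated ring B and bonded to O1, so the corresponding CH2 of the open-chain ring B benzyl ether is the best hydride donor in the molecule and can be oxidised to an oxocarbenium ion.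
- Forward: the ring A aldehyde is propargylated (C2–C3), the carbinol is benzylated with the ring B unit (O1–C6), the alkyne becomes the enol acetate, and the oxane, the only ring made, closes by C5–C6 bond formation. Ketone reduction and two deprotections finish.
- Stereochemistry: C2 (S) comes from a catalyst-controlled propargylation. C6 (S) is relayed from C2 through the chair transition state of the ring closure. C4 (R) comes from axial hydride delivery to the ketone. The target is all-cis, (2S,4R,6S).

Key step: step 10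

Assumption: the (R) phosphoric acid is taken to steer the allenylboronate to the Re face of the linear ring A aldehyde, the face it selects with benzaldehyde; if the opposite sense were found, the (S) acid would be used with no other change.

**Route**

Step 1
Reactants: 1 3-(4-hydroxy-3-methoxyphenyl)propanoic acid
Product: 2 methyl 3-(4-hydroxy-3-methoxyphenyl)propanoate
Conditions: MeOH, H2SO4 (cat.), reflux
Reagents that add atoms: methanol (SMILES CO)
Why: Fischer esterification of an unhindered acid in excess methanol should go to completion and leaves the phenol untouched.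

Step 2
Reactants: 2 methyl 3-(4-hydroxy-3-methoxyphenyl)propanoate
Product: 3 methyl 3-[3-methoxy-4-(tosyloxy)phenyl]propanoate
Conditions: TsCl, Et3N, DMAP (cat.), CH2Cl2, 0 °C to rt
Reagents that add atoms: 4-toluenesulfonyl chloride (SMILES Cc1ccc(cc1)S(Cl)(=O)=O)
Why: O-sulfonylation of the phenol gives an aryl tosylate that masks the phenol through the hydride and acid steps and raises the oxidation potential of ring A for step 10.

Step 3
Reactants: 3 methyl 3-[3-methoxy-4-(tosyloxy)phenyl]propanoate
Product: 5 3-[3-methoxy-4-(tosyloxy)phenyl]propanal, via aluminium hemiacetal 4 (not isolated)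
Conditions: i-Bu2AlH (1.05 equiv), CH2Cl2, −78 °C; MeOH, then aq. potassium sodium tartrate
Reagents that add atoms: none
Why: partial reduction of a methyl ester with i-Bu2AlH stops at the tetrahedral aluminium hemiacetal 4 at −78 °C, which releases the aldehyde only on work-up, and the aryl sulfonate is inert to the hydride at this temperature.

Step 4
Reactants: 5 3-[3-methoxy-4-(tosyloxy)phenyl]propanal; 6 allenylboronic acid pinacol ester (4,4,5,5-tetramethyl-2-(propa-1,2-dien-1-yl)-1,3,2-dioxaborolane)
Product: 8 4-[(3S)-3-hydroxyhex-5-yn-1-yl]-2-methoxyphenyl 4-methylbenzenesulfonate, via boronate ester 7 (not isolated)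
Conditions: 6 (1.5 equiv), (R)-TRIP [(R)-3,3'-bis(2,4,6-triisopropylphenyl)-1,1'-binaphthyl-2,2'-diyl hydrogen phosphate] (10 mol %), 4 Å MS, toluene, −20 °C; aq. NaHCO3 work-up
Reagents that add atoms: none
Why: chiral phosphoric acid-catalysed asymmetric propargylation (allenylboration) proceeds through a closed six-membered SE2' transition state in which the acid binds a boronate oxygen and the formyl hydrogen, so only the homopropargylic carbinol should form and the (R) acid should direct attack to the Re face of 5, setting C2 as (S).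

Step 5
Reactants: 9 3,4-dihydroxy-5-methoxybenzaldehyde
Product: 10 3,4-bis(benzyloxy)-5-methoxybenzaldehyde
Conditions: BnBr (2.5 equiv), K2CO3, DMF, 60 °C
Reagents that add atoms: benzyl bromide (SMILES BrCc1ccccc1)
Why: Williamson etherification of both phenoxides installs benzyl ethers that keep ring B electron-rich for step 10 and can be removed at the end under neutral conditions.

Step 6
Reactants: 10 3,4-bis(benzyloxy)-5-methoxybenzaldehyde
Product: 11 [3,4-bis(benzyloxy)-5-methoxyphenyl]methanol
Conditions: NaBH4, MeOH–THF, 0 °C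
Reagents that add atoms: none
Why: borohydride reduction of an aromatic aldehyde to the benzylic alcohol is fast and does not touch the aryl ethers.

Step 7
Reactants: 11 [3,4-bis(benzyloxy)-5-methoxyphenyl]methanol
Product: 12 [3,4-bis(benzyloxy)-5-methoxyphenyl]methyl 2,2,2-trichloroacetimidate
Conditions: Cl3CCN (1.5 equiv), DBU (10 mol %), CH2Cl2, 0 °C; filtration through Et3N-treated silica
Reagents that add atoms: trichloroacetonitrile (SMILES N#CC(Cl)(Cl)Cl)
Why: base-catalysed addition of the benzylic alkoxide to the nitrile (imidate formation) gives an O-benzyl donor that is activated later by acid and is used without storage.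

Step 8
Reactants: 8 4-[(3S)-3-hydroxyhex-5-yn-1-yl]-2-methoxyphenyl 4-methylbenzenesulfonate; 12 [3,4-bis(benzyloxy)-5-methoxyphenyl]methyl 2,2,2-trichloroacetimidate
Product: 13 4-[(3S)-3-{[3,4-bis(benzyloxy)-5-methoxyphenyl]methoxy}hex-5-yn-1-yl]-2-methoxyphenyl 4-methylbenzenesulfonate
Conditions: 12 (1.5 equiv, slow addition), TfOH (2 mol %), 4 Å MS, CH2Cl2, −20 to 0 °C
Reagents that add atoms: none
Why: acid-catalysed trichloroacetimidate benzylation ionises the protonated imidate to a benzylic cation stabilised by the 4-alkoxy group, which the secondary alcohol captures with loss of trichloroacetamide, and because no alkoxide is formed the aryl tosylate, the terminal alkyne and the C2 configuration are not at risk.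

Step 9
Reactants: 13 4-[(3S)-3-{[3,4-bis(benzyloxy)-5-methoxyphenyl]methoxy}hex-5-yn-1-yl]-2-methoxyphenyl 4-methylbenzenesulfonate
Product: 14 (4S)-4-{[3,4-bis(benzyloxy)-5-methoxyphenyl]methoxy}-6-[3-methoxy-4-(tosyloxy)phenyl]hex-1-en-2-yl acetate
Conditions: [Ru(p-cymene)Cl2]2 (2 mol %), P(2-furyl)3 (4 mol %), Na2CO3 (10 mol %), AcOH (2 equiv), toluene, 80 °C
Reagents that add atoms: acetic acid (SMILES CC(=O)O)
Why: ruthenium-catalysed Markovnikov hydroacyloxylation of a terminal alkyne with the furylphosphine/carbonate system places the acetate on the internal carbon, giving the 2-acetoxyalkene without touching the ethers or the tosylate.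

Step 10
Reactants: 14 (4S)-4-{[3,4-bis(benzyloxy)-5-methoxyphenyl]methoxy}-6-[3-methoxy-4-(tosyloxy)phenyl]hex-1-en-2-yl acetate
Product: 17 (2S,6S)-2-[3,4-bis(benzyloxy)-5-methoxyphenyl]-6-{2-[3-methoxy-4-(tosyloxy)phenyl]ethyl}oxan-4-one, via oxocarbenium ion 15 (not isolated), via acetylated oxocarbenium ion 16 (not isolated)
Conditions: DDQ (2 equiv), 2,6-dichloropyridine (4 equiv), 4 Å MS, ClCH2CH2Cl, rt
Reagents that add atoms: none
Why: DDQ removes a hydride equivalent from the benzylic CH2 of the ring B benzyl ether (electron transfer from the trialkoxy arene, then loss of the benzylic hydrogen), giving the (E)-oxocarbenium ion 15 stabilised by ring B and O1; enol acetate carbon C5 then bonds to C6 to give the acetylated oxocarbenium ion 16, which hands its acetyl group to the reduced quinone and leaves ketone 17. The closest known reaction type is the DDQ-mediated oxidative C–H cleavage of electron-rich benzylic ethers with capture of the oxocarbenium ion by a tethered enol acetate, a Prins-type cyclisation that needs no acetal precursor. The oxane closes in a 6-endo-trig mode with respect to both partners, since O1=C6 and C4=C5 all end up inside the ring. C6 is the only new stereocenter and is controlled by C2: in the chair transition state the 2-arylethyl chain at C2 and ring B on the (E)-oxocarbenium ion both sit equatorial, which should give the 2,6-cis ketone with C6 (S). The step needs oxidation at the ring B benzylic CH2 only: the tosylate keeps ring A out of reach of DDQ, the OCH2Ph hydrogens are not benzylic to the oxidised arene and would lead to a poorly stabilised aryloxycarbenium ion, and the C6–H of 17 is deactivated by the inductive pull of the C4 carbonyl. Molecular sieves exclude the water that would divert 15 to aldehyde and alcohol, and 2,6-dichloropyridine buffers the acidic hydroquinone so that the enol acetate is not protonated.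

Step 11
Reactants: 17 (2S,6S)-2-[3,4-bis(benzyloxy)-5-methoxyphenyl]-6-{2-[3-methoxy-4-(tosyloxy)phenyl]ethyl}oxan-4-one
Product: 18 4-{2-[(2S,4R,6S)-6-[3,4-bis(benzyloxy)-5-methoxyphenyl]-4-hydroxyoxan-2-yl]ethyl}-2-methoxyphenyl 4-methylbenzenesulfonate
Conditions: NaBH4, MeOH–CH2Cl2, −40 to 0 °C
Reagents that add atoms: none
Why: borohydride reduction of the chair oxan-4-one with both substituents equatorial should proceed by axial attack of the small hydride, placing the new hydroxyl equatorial and cis to both substituents, which sets C4 as (R).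

Step 12
Reactants: 18 4-{2-[(2S,4R,6S)-6-[3,4-bis(benzyloxy)-5-methoxyphenyl]-4-hydroxyoxan-2-yl]ethyl}-2-methoxyphenyl 4-methylbenzenesulfonate
Product: 19 (2S,4R,6S)-2-[3,4-bis(benzyloxy)-5-methoxyphenyl]-6-[2-(4-hydroxy-3-methoxyphenyl)ethyl]oxan-4-ol
Conditions: Mg turnings (10 equiv), MeOH, rt
Reagents that add atoms: none
Why: reductive desulfonylation by electron transfer from magnesium cleaves the S–O bond of the aryl tosylate to phenoxide and sulfinate without touching benzyl ethers or the oxane, and it is placed before debenzylation so that the catechol never meets the basic methoxide medium.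

Step 13
Reactants: 19 (2S,4R,6S)-2-[3,4-bis(benzyloxy)-5-methoxyphenyl]-6-[2-(4-hydroxy-3-methoxyphenyl)ethyl]oxan-4-ol
Product: 20 (2S,4R,6S)-2-(3,4-dihydroxy-5-methoxyphenyl)-6-[2-(4-hydroxy-3-methoxyphenyl)ethyl]oxan-4-ol (CNP0399218.1)
Conditions: H2 (1 atm), 10% Pd/C, EtOAc, rt, stopped after uptake of two equivalents
Reagents that add atoms: none
Why: catalytic hydrogenolysis of the two aryl benzyl ethers frees the catechol under neutral, reducing conditions, and the cyclic benzylic C6–O1 bond should be cleaved much more slowly, so no stereocenter is touched.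

**Compound list**

1 | 3-(4-hydroxy-3-methoxyphenyl)propanoic acid | COc1cc(CCC(=O)O)ccc1O | starting material
2 | methyl 3-(4-hydroxy-3-methoxyphenyl)propanoate | COC(=O)CCc1ccc(O)c(OC)c1 | intermediate
3 | methyl 3-[3-methoxy-4-(tosyloxy)phenyl]propanoate | COC(=O)CCc1ccc(OS(=O)(=O)c2ccc(C)cc2)c(OC)c1 | intermediate
4 | aluminium hemiacetal, diisobutylaluminium derivative of the methyl hemiacetal of 5 (not isolated) | COC(CCc1ccc(OS(=O)(=O)c2ccc(C)cc2)c(OC)c1)O[Al](CC(C)C)CC(C)C | intermediate
5 | 3-[3-methoxy-4-(tosyloxy)phenyl]propanal | O=CCCc1ccc(OS(=O)(=O)c2ccc(C)cc2)c(OC)c1 | intermediate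
6 | allenylboronic acid pinacol ester | C=C=CB1OC(C)(C)C(C)(C)O1 | starting material
7 | boronate ester, O-pinacolboryl derivative of 8 (not isolated) | COc1cc(CC[C@H](OB2OC(C)(C)C(C)(C)O2)CC#C)ccc1OS(=O)(=O)c1ccc(C)cc1 | intermediate
8 | 4-[(3S)-3-hydroxyhex-5-yn-1-yl]-2-methoxyphenyl 4-methylbenzenesulfonate | COc1cc(CC[C@H](O)CC#C)ccc1OS(=O)(=O)c1ccc(C)cc1 | intermediate
9 | 3,4-dihydroxy-5-methoxybenzaldehyde | COc1cc(C=O)cc(O)c1O | starting material
10 | 3,4-bis(benzyloxy)-5-methoxybenzaldehyde | COc1cc(C=O)cc(OCc2ccccc2)c1OCc1ccccc1 | intermediate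
11 | [3,4-bis(benzyloxy)-5-methoxyphenyl]methanol | COc1cc(CO)cc(OCc2ccccc2)c1OCc1ccccc1 | intermediate
12 | [3,4-bis(benzyloxy)-5-methoxyphenyl]methyl 2,2,2-trichloroacetimidate | COc1cc(COC(=N)C(Cl)(Cl)Cl)cc(OCc2ccccc2)c1OCc1ccccc1 | intermediate
13 | 4-[(3S)-3-{[3,4-bis(benzyloxy)-5-methoxyphenyl]methoxy}hex-5-yn-1-yl]-2-methoxyphenyl 4-methylbenzenesulfonate | COc1cc(CC[C@H](OCc2cc(OCc3ccccc3)c(OCc3ccccc3)c(OC)c2)CC#C)ccc1OS(=O)(=O)c1ccc(C)cc1 | intermediate
14 | (4S)-4-{[3,4-bis(benzyloxy)-5-methoxyphenyl]methoxy}-6-[3-methoxy-4-(tosyloxy)phenyl]hex-1-en-2-yl acetate | COc1cc(CC[C@H](OCc2cc(OCc3ccccc3)c(OCc3ccccc3)c(OC)c2)CC(=C)OC(C)=O)ccc1OS(=O)(=O)c1ccc(C)cc1 | intermediate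
15 | (E)-oxocarbenium ion from 14, O1=C6 cation (not isolated) | COc1cc(CC[C@H](/[O+]=C/c2cc(OCc3ccccc3)c(OCc3ccccc3)c(OC)c2)CC(=C)OC(C)=O)ccc1OS(=O)(=O)c1ccc(C)cc1 | intermediate
16 | acetylated oxocarbenium ion, O-acetyl cation of 17 (not isolated) | COc1cc(CC[C@H]2CC(=[O+]C(C)=O)C[C@@H](c3cc(OCc4ccccc4)c(OCc4ccccc4)c(OC)c3)O2)ccc1OS(=O)(=O)c1ccc(C)cc1 | intermediate
17 | (2S,6S)-2-[3,4-bis(benzyloxy)-5-methoxyphenyl]-6-{2-[3-methoxy-4-(tosyloxy)phenyl]ethyl}oxan-4-one | COc1cc(CC[C@H]2CC(=O)C[C@@H](c3cc(OCc4ccccc4)c(OCc4ccccc4)c(OC)c3)O2)ccc1OS(=O)(=O)c1ccc(C)cc1 | intermediate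
18 | 4-{2-[(2S,4R,6S)-6-[3,4-bis(benzyloxy)-5-methoxyphenyl]-4-hydroxyoxan-2-yl]ethyl}-2-methoxyphenyl 4-methylbenzenesulfonate | COc1cc(CC[C@H]2C[C@@H](O)C[C@@H](c3cc(OCc4ccccc4)c(OCc4ccccc4)c(OC)c3)O2)ccc1OS(=O)(=O)c1ccc(C)cc1 | intermediate
19 | (2S,4R,6S)-2-[3,4-bis(benzyloxy)-5-methoxyphenyl]-6-[2-(4-hydroxy-3-methoxyphenyl)ethyl]oxan-4-ol | COc1cc(CC[C@H]2C[C@@H](O)C[C@@H](c3cc(OCc4ccccc4)c(OCc4ccccc4)c(OC)c3)O2)ccc1O | intermediate
20 | (2S,4R,6S)-2-(3,4-dihydroxy-5-methoxyphenyl)-6-[2-(4-hydroxy-3-methoxyphenyl)ethyl]oxan-4-ol | COc1cc(CC[C@H]2C[C@@H](O)C[C@@H](c3cc(O)c(O)c(OC)c3)O2)ccc1O | target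

**Step count**

Total steps: 13. Longest linear sequence: 10 steps (1 to 20 through steps 1–4 and 8–13); the ring B branch (steps 5–7) joins at step 8.

**Steps most likely to fail**

Step 10 (key step). The oxidation may be outrun by oxidative cleavage of the ether through adventitious water, by attack at the aryl benzyl ethers, or by a second oxidation of the product at C6. The fallback makes the same oxocarbenium ion by condensation instead of C–H cleavage. It sets out from aldehyde 5. Allylboration with allylboronic acid pinacol ester under the same (R)-TRIP catalysis gives 4-[(3S)-3-hydroxyhex-5-en-1-yl]-2-methoxyphenyl 4-methylbenzenesulfonate F1. Prins cyclisation of this alcohol with aldehyde 10 in CF3CO2H/CH2Cl2 passes through the same chair and gives the all-cis ester (2S,4R,6S)-2-[3,4-bis(benzyloxy)-5-methoxyphenyl]-6-{2-[3-methoxy-4-(tosyloxy)phenyl]ethyl}oxan-4-yl trifluoroacetate F2. Brief methanolysis (K2CO3, MeOH, 0 °C) returns to the route at alcohol 18, so steps 8–11 are bypassed.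

Step 4. Facial selectivity on an unbranched aliphatic aldehyde may be insufficient, and any error at C2 is carried into C6 and C4. The fallback sets C2 by hydrogenation and sets out from ester 3. Crossed Claisen condensation with the lithium enolate of methyl acetate (LiN(i-Pr)2, THF, −78 °C) gives methyl 5-[3-methoxy-4-(tosyloxy)phenyl]-3-oxopentanoate F3. Noyori hydrogenation with [RuCl2((S)-BINAP)] (H2, MeOH, 50 °C) gives methyl (3S)-3-hydroxy-5-[3-methoxy-4-(tosyloxy)phenyl]pentanoate F4. Etherification with imidate 12 under the conditions of step 8 gives methyl (3S)-3-{[3,4-bis(benzyloxy)-5-methoxyphenyl]methoxy}-5-[3-methoxy-4-(tosyloxy)phenyl]pentanoate F5. Reduction with i-Bu2AlH at −78 °C gives (3S)-3-{[3,4-bis(benzyloxy)-5-methoxyphenyl]methoxy}-5-[3-methoxy-4-(tosyloxy)phenyl]pentanal F6. Ohira–Bestmann homologation (dimethyl (1-diazo-2-oxopropyl)phosphonate, K2CO3, MeOH) returns to the route at alkyne 13.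

Step 8. The benzylic cation from 12 may be consumed by self-alkylation of the electron-rich rings, or the imidate may rearrange to the amide faster than the secondary alcohol is alkylated. The fallback is a reductive etherification that sets out from alcohol 8. Silylation (Me3SiCl, imidazole, CH2Cl2) gives 2-methoxy-4-[(3S)-3-(trimethylsilyloxy)hex-5-yn-1-yl]phenyl 4-methylbenzenesulfonate F7. This silyl ether condenses with aldehyde 10 under catalytic Me3SiOSO2CF3 and is reduced in the same flask by Et3SiH (CH2Cl2, −78 °C), returning to the route at ether 13; steps 6 and 7 are then not needed.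

**Further compounds**

F1 | step 10 | 4-[(3S)-3-hydroxyhex-5-en-1-yl]-2-methoxyphenyl 4-methylbenzenesulfonate | COc1cc(CC[C@H](O)CC=C)ccc1OS(=O)(=O)c1ccc(C)cc1
F2 | step 10 | (2S,4R,6S)-2-[3,4-bis(benzyloxy)-5-methoxyphenyl]-6-{2-[3-methoxy-4-(tosyloxy)phenyl]ethyl}oxan-4-yl trifluoroacetate | COc1cc(CC[C@H]2C[C@@H](OC(=O)C(F)(F)F)C[C@@H](c3cc(OCc4ccccc4)c(OCc4ccccc4)c(OC)c3)O2)ccc1OS(=O)(=O)c1ccc(C)cc1
F3 | step 4 | methyl 5-[3-methoxy-4-(tosyloxy)phenyl]-3-oxopentanoate | COC(=O)CC(=O)CCc1ccc(OS(=O)(=O)c2ccc(C)cc2)c(OC)c1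
F4 | step 4 | methyl (3S)-3-hydroxy-5-[3-methoxy-4-(tosyloxy)phenyl]pentanoate | COc1cc(CC[C@H](O)CC(=O)OC)ccc1OS(=O)(=O)c1ccc(C)cc1
F5 | step 4 | methyl (3S)-3-{[3,4-bis(benzyloxy)-5-methoxyphenyl]methoxy}-5-[3-methoxy-4-(tosyloxy)phenyl]pentanoate | COc1cc(CC[C@H](OCc2cc(OCc3ccccc3)c(OCc3ccccc3)c(OC)c2)CC(=O)OC)ccc1OS(=O)(=O)c1ccc(C)cc1
F6 | step 4 | (3S)-3-{[3,4-bis(benzyloxy)-5-methoxyphenyl]methoxy}-5-[3-methoxy-4-(tosyloxy)phenyl]pentanal | COc1cc(CC[C@H](OCc2cc(OCc3ccccc3)c(OCc3ccccc3)c(OC)c2)CC=O)ccc1OS(=O)(=O)c1ccc(C)cc1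
F7 | step 8 | 2-methoxy-4-[(3S)-3-(trimethylsilyloxy)hex-5-yn-1-yl]phenyl 4-methylbenzenesulfonate | COc1cc(CC[C@H](O[Si](C)(C)C)CC#C)ccc1OS(=O)(=O)c1ccc(C)cc1
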